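**Plan**

1. Benzofuran numbering is used: O1, C2 (aryl), C3 (ester), C3a, C4–C7, C7a; ring A is the fused benzene, ring B the catechol. Retrosynthetically the benzyl ethers come off first, C7–OH goes back through C7–B to C7–Br, and ring A is then cut at C3a–C4 and C7–C7a.
2. Enabling feature: O1–C2–C3–C3a–C7a is the skeleton of a trans γ-aryl paraconic ester lactone (C7a is the lactone carbonyl carbon). Its enol silyl ether C3a=C7a is an electron-rich two-carbon unit, and C4–C7 with the C5 acrylate and a C7 bromine map onto an electron-poor 3-bromo-2-pyranone diene.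
3. Lactone branch, forward: imide formation, Evans syn aldol with lactonisation (C2–C3 bond and the five-membered O-heterocycle), auxiliary removal, methyl ester, O-silylation.
4. Pyranone branch, forward: coumalic acid to 3,5-dibromo-2-pyranone, then C5-selective Stille coupling with an (E)-stannylacrylate made from methyl propiolate.
5. Union and finish: inverse-demand Diels–Alder reaction, CO2 loss and silanol loss build ring A on the intact dihydrofuran; then C7–Br to C7–Bpin to C7–OH, and BCl3 debenzylation.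
6. Stereochemistry: C2 (R) and C3 (R), trans, both come from the (R)-4-benzyl-oxazolidinone-controlled syn aldol and are carried through unchanged; the E acrylate comes from syn-stannylcupration and is retained in the Stille coupling.

Key step: step 9

Remark: benzofuran numbering is applied to the lactone-derived atoms from step 2 onward (C3a is the lactone α-carbon); closure of aldol adduct 5 to lactone 6 is assumed to need no more than a trace of acid.

**Route**

Step 1
Reactants: 1 (R)-4-benzyl-1,3-oxazolidin-2-one; 2 methyl 4-chloro-4-oxobutanoate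
Product: 3 methyl 4-[(4R)-4-benzyl-2-oxo-1,3-oxazolidin-3-yl]-4-oxobutanoate
Conditions: n-BuLi, THF, −78 °C; then 2, −78 → 0 °C
Reagents that add atoms: none
Why: N-acylation of the lithiated oxazolidinone by an acid chloride is the standard entry to Evans imides, and at −78 °C the acyl chloride reacts far faster than the methyl ester.

Step 2
Reactants: 3 methyl 4-[(4R)-4-benzyl-2-oxo-1,3-oxazolidin-3-yl]-4-oxobutanoate; 4 3,4-bis(benzyloxy)benzaldehyde
Product: 6 (4R)-4-benzyl-3-{(2R,3R)-2-[3,4-bis(benzyloxy)phenyl]-5-oxooxolane-3-carbonyl}-1,3-oxazolidin-2-one, via syn-aldol adduct 5 (not isolated)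
Conditions: Bu2BOTf, iPr2NEt, CH2Cl2, 0 °C; 4, −78 → 0 °C; pH 7 buffer, MeOH, H2O2, 0 °C; then PPTS (cat.), CH2Cl2, rt
Reagents that add atoms: none
Why: In this Evans syn aldol reaction only the imide is enolised, to the Z boron enolate, which adds through a closed chair Zimmerman–Traxler transition state on the face away from the (R)-benzyl group and so sets C3 (R) and C2 (R) in a syn relationship; the new hydroxyl then closes onto the γ-methyl ester (5-exo-trig lactonisation), which turns the syn aldol into the trans 2,3-disubstituted lactone.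

Step 3
Reactants: 6 (4R)-4-benzyl-3-{(2R,3R)-2-[3,4-bis(benzyloxy)phenyl]-5-oxooxolane-3-carbonyl}-1,3-oxazolidin-2-one
Product: 8 (2R,3R)-2-[3,4-bis(benzyloxy)phenyl]-5-oxooxolane-3-carboxylic acid, via peroxy acid 7 (not isolated)
Conditions: LiOH, H2O2, THF–H2O, 0 °C; Na2SO3 aq; then 1 M HCl to pH 2
Reagents that add atoms: hydrogen peroxide, OO
Why: Hydroperoxide cleavage of an Evans imide attacks the exocyclic carbonyl selectively, sulfite reduces the peroxy acid, and any lactone opened by hydroxide recloses on acidification, so C2 and C3 should stay untouched.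

Step 4
Reactants: 8 (2R,3R)-2-[3,4-bis(benzyloxy)phenyl]-5-oxooxolane-3-carboxylic acid
Product: 9 methyl (2R,3R)-2-[3,4-bis(benzyloxy)phenyl]-5-oxooxolane-3-carboxylate
Conditions: TMSCHN2, PhMe–MeOH, 0 °C → rt
Reagents that add atoms: trimethylsilyldiazomethane, C[Si](C)(C)C=[N+]=[N-]
Why: Diazoalkane esterification of a carboxylic acid runs under neutral conditions, so neither the lactone nor the epimerisable C3 centre is at risk.

Step 5
Reactants: 9 methyl (2R,3R)-2-[3,4-bis(benzyloxy)phenyl]-5-oxooxolane-3-carboxylate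
Product: 10 methyl (2R,3R)-2-[3,4-bis(benzyloxy)phenyl]-5-[(tert-butyldimethylsilyl)oxy]-2,3-dihydrofuran-3-carboxylate
Conditions: TBSOTf, Et3N, CH2Cl2, 0 °C → rt; non-aqueous work-up (pentane), used crude
Reagents that add atoms: tert-butyldimethylsilyl trifluoromethanesulfonate, CC(C)(C)[Si](C)(C)OS(=O)(=O)C(F)(F)F
Why: In this soft enolisation (silyl triflate and amine) the lactone carbonyl is more Lewis basic and its α-CH2 more acidic and less hindered than the tertiary α-CH of the acyclic methyl ester, so O-silylation should give the endocyclic ketene silyl acetal C3a=C7a, as is routine for γ-butyrolactones, without touching a stereocentre.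

Step 6
Reactants: 11 coumalic acid (2-oxo-2H-pyran-5-carboxylic acid)
Product: 12 3,5-dibromo-2H-pyran-2-one
Conditions: NBS (2.5 equiv), LiOAc, MeCN–H2O, rt
Reagents that add atoms: N-bromosuccinimide, O=C1CCC(=O)N1Br
Why: In this known bromodecarboxylation the coumalate anion is brominated ipso at C5 with loss of CO2 and a second equivalent of NBS brominates the enol-ether-like C3.

Step 7
Reactants: 13 methyl propiolate
Product: 14 methyl (E)-3-(tributylstannyl)prop-2-enoate
Conditions: Bu3SnH, LiN(iPr)2, THF, 0 °C; CuBr·SMe2, −78 °C; 13 and MeOH, −78 °C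
Reagents that add atoms: tributyltin hydride, CCCC[SnH](CCCC)CCCC
Why: syn-Stannylcupration of an ynoate places tin on the β-carbon and copper on the α-carbon from the same side, and protonation by the methanol present at −78 °C, before the vinylcopper species can isomerise, leaves tin and ester trans (E).

Step 8
Reactants: 12 3,5-dibromo-2H-pyran-2-one; 14 methyl (E)-3-(tributylstannyl)prop-2-enoate
Product: 15 methyl (E)-3-(3-bromo-2-oxo-2H-pyran-5-yl)prop-2-enoate
Conditions: Pd(PPh3)4 (cat.), CuI (1.0 equiv), DMF, 50 °C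
Reagents that add atoms: none
Why: In the Stille coupling of 3,5-dibromo-2-pyranone a full equivalent of CuI in DMF is known to turn the site of coupling from C3 to C5 for aryl and vinyl stannanes (the C5–palladium species transmetalates faster under Curtin–Hammett conditions), and the vinyl group is transferred with retention of its E geometry.

Step 9
Reactants: 10 methyl (2R,3R)-2-[3,4-bis(benzyloxy)phenyl]-5-[(tert-butyldimethylsilyl)oxy]-2,3-dihydrofuran-3-carboxylate; 15 methyl (E)-3-(3-bromo-2-oxo-2H-pyran-5-yl)prop-2-enoate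
Product: 18 methyl (2R,3R)-2-[3,4-bis(benzyloxy)phenyl]-7-bromo-5-[(E)-3-methoxy-3-oxoprop-1-enyl]-2,3-dihydro-1-benzofuran-3-carboxylate, via bridged lactone adduct 16 (not isolated), via silyloxy dihydroarene 17 (not isolated)
Conditions: 10 (1.5 equiv), BHT (cat.), PhMe, 110 °C, sealed tube
Reagents that add atoms: none
Why: The electron-rich ketene silyl acetal and the electron-poor pyranone combine in an inverse-electron-demand Diels–Alder reaction in which the nucleophilic C3a bonds to pyranone C6 (the future C4), where the developing charge is taken up by both the lactone carbonyl and the acrylate, and C7a bonds to the bromine-bearing pyranone C3 (the future C7), giving bridged lactone 16. Retro-[4+2] loss of CO2 then gives dihydroarene 17, and elimination of silanol across C3a–C7a aromatises ring A. The closest known reaction type is the annulation of 3-halo or acceptor-substituted 2-pyranones with ketene acetals and enol ethers to aryl ethers (cycloaddition, CO2 loss, loss of ROH). Ring A closes by an intermolecular [4+2] cycloaddition; should the two bonds form one after the other, the second is a 6-exo-trig attack of the pyranone dienolate carbon on the oxocarbenium carbon C7a. No stereocentre is created that survives, because both new sp3 centres become aromatic carbons, so facial and endo/exo selectivity are irrelevant and C2 and C3 are simply carried along under neutral conditions. The step needs two selectivities: the stated regiochemistry, secured by the polarity match of the ketene acetal β-carbon with pyranone C6, and loss of silanol instead of O1, secured by the better silanolate leaving group and by the five-membered ring, which holds the C7a–O1 bond near the plane of the forming arene while the C7a–OSi bond stands axial and aligned with the π system.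

Step 10
Reactants: 18 methyl (2R,3R)-2-[3,4-bis(benzyloxy)phenyl]-7-bromo-5-[(E)-3-methoxy-3-oxoprop-1-enyl]-2,3-dihydro-1-benzofuran-3-carboxylate
Product: 19 methyl (2R,3R)-2-[3,4-bis(benzyloxy)phenyl]-5-[(E)-3-methoxy-3-oxoprop-1-enyl]-7-(4,4,5,5-tetramethyl-1,3,2-dioxaborolan-2-yl)-2,3-dihydro-1-benzofuran-3-carboxylate
Conditions: B2pin2, PdCl2(dppf) (cat.), KOAc, 1,4-dioxane, 85 °C
Reagents that add atoms: bis(pinacolato)diboron, CC1(C)OB(OC1(C)C)B1OC(C)(C)C(C)(C)O1
Why: Miyaura borylation of an aryl bromide tolerates esters, benzyl ethers and the β-substituted acrylate, and KOAc is too weak a base to open the dihydrofuran by β-elimination from C3.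

Step 11
Reactants: 19 methyl (2R,3R)-2-[3,4-bis(benzyloxy)phenyl]-5-[(E)-3-methoxy-3-oxoprop-1-enyl]-7-(4,4,5,5-tetramethyl-1,3,2-dioxaborolan-2-yl)-2,3-dihydro-1-benzofuran-3-carboxylate
Product: 20 methyl (2R,3R)-2-[3,4-bis(benzyloxy)phenyl]-7-hydroxy-5-[(E)-3-methoxy-3-oxoprop-1-enyl]-2,3-dihydro-1-benzofuran-3-carboxylate
Conditions: NaBO3·4H2O, THF–H2O, rt
Reagents that add atoms: sodium perborate (NaBO3), [Na+].[O-]OB=O
Why: Perborate oxidation of an aryl boronate (1,2-shift of the aryl group from boron to oxygen, then hydrolysis) gives the phenol under mildly basic conditions that should leave the methyl esters, the acrylate and the C3 centre alone.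

Step 12
Reactants: 20 methyl (2R,3R)-2-[3,4-bis(benzyloxy)phenyl]-7-hydroxy-5-[(E)-3-methoxy-3-oxoprop-1-enyl]-2,3-dihydro-1-benzofuran-3-carboxylate
Product: 21 methyl (2R,3R)-2-(3,4-dihydroxyphenyl)-7-hydroxy-5-[(E)-3-methoxy-3-oxoprop-1-enyl]-2,3-dihydro-1-benzofuran-3-carboxylate
Conditions: BCl3, C6HMe5, CH2Cl2, −78 °C; MeOH quench
Reagents that add atoms: none
Why: Lewis acid debenzylation of aryl benzyl ethers with BCl3 and pentamethylbenzene as benzyl cation scavenger cleaves only the O–benzyl bonds at −78 °C and spares the methyl esters, the dihydrofuran and the acrylate double bond, which hydrogenolysis would reduce.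

**Compound list**

1 | (R)-4-benzyl-1,3-oxazolidin-2-one | O=C1N[C@H](Cc2ccccc2)CO1 | starting material
2 | methyl 4-chloro-4-oxobutanoate | COC(=O)CCC(Cl)=O | starting material
3 | methyl 4-[(4R)-4-benzyl-2-oxo-1,3-oxazolidin-3-yl]-4-oxobutanoate | COC(=O)CCC(=O)N1[C@H](Cc2ccccc2)COC1=O | intermediate
4 | 3,4-bis(benzyloxy)benzaldehyde | O=Cc1ccc(OCc2ccccc2)c(OCc2ccccc2)c1 | starting material
5 | methyl (3R,4R)-3-[(4R)-4-benzyl-2-oxo-1,3-oxazolidine-3-carbonyl]-4-[3,4-bis(benzyloxy)phenyl]-4-hydroxybutanoate (syn-aldol adduct) | COC(=O)C[C@@H](C(=O)N1[C@H](Cc2ccccc2)COC1=O)[C@@H](O)c1ccc(OCc2ccccc2)c(OCc2ccccc2)c1 | intermediate (not isolated)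
6 | (4R)-4-benzyl-3-{(2R,3R)-2-[3,4-bis(benzyloxy)phenyl]-5-oxooxolane-3-carbonyl}-1,3-oxazolidin-2-one | O=C1C[C@@H](C(=O)N2[C@H](Cc3ccccc3)COC2=O)[C@H](c2ccc(OCc3ccccc3)c(OCc3ccccc3)c2)O1 | intermediate
7 | (2R,3R)-2-[3,4-bis(benzyloxy)phenyl]-5-oxooxolane-3-carboperoxoic acid | O=C1C[C@@H](C(=O)OO)[C@H](c2ccc(OCc3ccccc3)c(OCc3ccccc3)c2)O1 | intermediate (not isolated)
8 | (2R,3R)-2-[3,4-bis(benzyloxy)phenyl]-5-oxooxolane-3-carboxylic acid | O=C1C[C@@H](C(=O)O)[C@H](c2ccc(OCc3ccccc3)c(OCc3ccccc3)c2)O1 | intermediate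
9 | methyl (2R,3R)-2-[3,4-bis(benzyloxy)phenyl]-5-oxooxolane-3-carboxylate | O=C1C[C@@H](C(=O)OC)[C@H](c2ccc(OCc3ccccc3)c(OCc3ccccc3)c2)O1 | intermediate
10 | methyl (2R,3R)-2-[3,4-bis(benzyloxy)phenyl]-5-[(tert-butyldimethylsilyl)oxy]-2,3-dihydrofuran-3-carboxylate | CC(C)(C)[Si](C)(C)OC1=C[C@@H](C(=O)OC)[C@H](c2ccc(OCc3ccccc3)c(OCc3ccccc3)c2)O1 | intermediate
11 | coumalic acid (2-oxo-2H-pyran-5-carboxylic acid) | OC(=O)C1=COC(=O)C=C1 | starting material
12 | 3,5-dibromo-2H-pyran-2-one | O=C1OC=C(Br)C=C1Br | intermediate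
13 | methyl propiolate | C#CC(=O)OC | starting material
14 | methyl (E)-3-(tributylstannyl)prop-2-enoate | CCCC[Sn](CCCC)(CCCC)/C=C/C(=O)OC | intermediate
15 | methyl (E)-3-(3-bromo-2-oxo-2H-pyran-5-yl)prop-2-enoate | COC(=O)/C=C/C1=COC(=O)C(Br)=C1 | intermediate
16 | bridged [4+2] adduct: a 2-oxabicyclo[2.2.2]oct-5-en-3-one whose saturated two-carbon bridge is the C3a–C7a bond of the dihydrofuran; Br on the bridgehead next to the carbonyl, acrylate on the ring alkene, OTBS on C7a; C2 R and C3 R, the four new centres undefined | O=C1OC2C(/C=C/C(=O)OC)=CC1(Br)C1(O[Si](C)(C)C(C)(C)C)O[C@@H](c3ccc(OCc4ccccc4)c(OCc4ccccc4)c3)[C@H](C(=O)OC)C21 | intermediate (not isolated)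
17 | methyl (2R,3R)-2-[3,4-bis(benzyloxy)phenyl]-7-bromo-7a-[(tert-butyldimethylsilyl)oxy]-5-[(E)-3-methoxy-3-oxoprop-1-enyl]-2,3,3a,7a-tetrahydro-1-benzofuran-3-carboxylate (cis ring fusion; C3a and C7a undefined) | COC(=O)/C=C/C1=CC2[C@@H](C(=O)OC)[C@H](c3ccc(OCc4ccccc4)c(OCc4ccccc4)c3)OC2(O[Si](C)(C)C(C)(C)C)C(Br)=C1 | intermediate (not isolated)
18 | methyl (2R,3R)-2-[3,4-bis(benzyloxy)phenyl]-7-bromo-5-[(E)-3-methoxy-3-oxoprop-1-enyl]-2,3-dihydro-1-benzofuran-3-carboxylate | COC(=O)/C=C/c1cc(Br)c2c(c1)[C@@H](C(=O)OC)[C@H](c1ccc(OCc3ccccc3)c(OCc3ccccc3)c1)O2 | intermediate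
19 | methyl (2R,3R)-2-[3,4-bis(benzyloxy)phenyl]-5-[(E)-3-methoxy-3-oxoprop-1-enyl]-7-(4,4,5,5-tetramethyl-1,3,2-dioxaborolan-2-yl)-2,3-dihydro-1-benzofuran-3-carboxylate | COC(=O)/C=C/c1cc(B3OC(C)(C)C(C)(C)O3)c2c(c1)[C@@H](C(=O)OC)[C@H](c1ccc(OCc3ccccc3)c(OCc3ccccc3)c1)O2 | intermediate
20 | methyl (2R,3R)-2-[3,4-bis(benzyloxy)phenyl]-7-hydroxy-5-[(E)-3-methoxy-3-oxoprop-1-enyl]-2,3-dihydro-1-benzofuran-3-carboxylate | COC(=O)/C=C/c1cc(O)c2c(c1)[C@@H](C(=O)OC)[C@H](c1ccc(OCc3ccccc3)c(OCc3ccccc3)c1)O2 | intermediate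
21 | methyl (2R,3R)-2-(3,4-dihydroxyphenyl)-7-hydroxy-5-[(E)-3-methoxy-3-oxoprop-1-enyl]-2,3-dihydro-1-benzofuran-3-carboxylate (CNP0529351.1) | COC(=O)/C=C/c1cc(O)c2c(c1)[C@@H](C(=O)OC)[C@H](c1ccc(O)c(O)c1)O2 | target

**Step count and risks**

Total step count: 12. Longest linear sequence: 9 steps (steps 1–5 and 9–12); the pyranone branch (steps 6–8) joins at step 9.

Steps most likely to fail:

Step 9. The aromatising elimination may expel the ring oxygen O1 from C7a instead of silanol, which opens the dihydrofuran. The fallback accepts this course and closes the ring afterwards. Setting out from 10 and 15, the same thermal cycloaddition and CO2 loss would then end in methyl (2R,3R)-3-[3,4-bis(benzyloxy)phenyl]-2-{3-bromo-2-[(tert-butyldimethylsilyl)oxy]-5-[(E)-3-methoxy-3-oxoprop-1-enyl]phenyl}-3-hydroxypropanoate F1. HF·pyridine in THF should free the phenol, methyl (2R,3R)-3-[3,4-bis(benzyloxy)phenyl]-2-{3-bromo-2-hydroxy-5-[(E)-3-methoxy-3-oxoprop-1-enyl]phenyl}-3-hydroxypropanoate F2. Catalytic TsOH in CH2Cl2 at 0 °C should then form the C2–O1 bond by dehydrative cycloetherification through the 4-benzyloxybenzyl cation, under thermodynamic control trans to the untouched C3 ester, and the route is rejoined at 18.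

Step 5. Silylation may take place at the methyl ester instead of the lactone, or the C3 proton may be lost with β-elimination of O1. The fallback masks the C3 carboxyl as a carboxylate during enolisation. Setting out from acid 8, LiN(SiMe3)2 (2.2 equiv) in THF at −78 °C should form the carboxylate–lactone enolate dianion, deprotonated only next to the lactone carbonyl as in the known α-alkylations of paraconic acids. TBSCl should silylate both oxygens to give tert-butyldimethylsilyl (2R,3R)-2-[3,4-bis(benzyloxy)phenyl]-5-[(tert-butyldimethylsilyl)oxy]-2,3-dihydrofuran-3-carboxylate F3. Heating F3 with 15 as in step 9, with the silyl ester lost on aqueous work-up, should give (2R,3R)-2-[3,4-bis(benzyloxy)phenyl]-7-bromo-5-[(E)-3-methoxy-3-oxoprop-1-enyl]-2,3-dihydro-1-benzofuran-3-carboxylic acid F4, and TMSCHN2 esterification rejoins the route at 18.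

Step 8. Coupling may take place at C3, the site preferred under ordinary Stille conditions, or at both bromides. The fallback introduces the side chain before the C3 bromine. Setting out from coumalic acid 11, bromodecarboxylation with one equivalent of NBS and LiOAc should give 5-bromo-2H-pyran-2-one F5. Stille coupling with 14 (Pd(PPh3)4, CuI cat., DMF) at its only C–Br bond should give methyl (E)-3-(2-oxo-2H-pyran-5-yl)prop-2-enoate F6. Electrophilic bromination at C3 with pyridinium tribromide in AcOH, the position at which methyl coumalate is brominated, rejoins the route at 15.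

Further compounds
F1 | step 9 | methyl (2R,3R)-3-[3,4-bis(benzyloxy)phenyl]-2-{3-bromo-2-[(tert-butyldimethylsilyl)oxy]-5-[(E)-3-methoxy-3-oxoprop-1-enyl]phenyl}-3-hydroxypropanoate | COC(=O)/C=C/c1cc(Br)c(O[Si](C)(C)C(C)(C)C)c(c1)[C@@H](C(=O)OC)[C@@H](O)c1ccc(OCc2ccccc2)c(OCc2ccccc2)c1
F2 | step 9 | methyl (2R,3R)-3-[3,4-bis(benzyloxy)phenyl]-2-{3-bromo-2-hydroxy-5-[(E)-3-methoxy-3-oxoprop-1-enyl]phenyl}-3-hydroxypropanoate | COC(=O)/C=C/c1cc(Br)c(O)c(c1)[C@@H](C(=O)OC)[C@@H](O)c1ccc(OCc2ccccc2)c(OCc2ccccc2)c1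
F3 | step 5 | tert-butyldimethylsilyl (2R,3R)-2-[3,4-bis(benzyloxy)phenyl]-5-[(tert-butyldimethylsilyl)oxy]-2,3-dihydrofuran-3-carboxylate | CC(C)(C)[Si](C)(C)OC1=C[C@@H](C(=O)O[Si](C)(C)C(C)(C)C)[C@H](c2ccc(OCc3ccccc3)c(OCc3ccccc3)c2)O1
F4 | step 5 | (2R,3R)-2-[3,4-bis(benzyloxy)phenyl]-7-bromo-5-[(E)-3-methoxy-3-oxoprop-1-enyl]-2,3-dihydro-1-benzofuran-3-carboxylic acid | COC(=O)/C=C/c1cc(Br)c2c(c1)[C@@H](C(=O)O)[C@H](c1ccc(OCc3ccccc3)c(OCc3ccccc3)c1)O2
F5 | step 8 | 5-bromo-2H-pyran-2-one | O=C1C=CC(Br)=CO1
F6 | step 8 | methyl (E)-3-(2-oxo-2H-pyran-5-yl)prop-2-enoate | COC(=O)/C=C/C1=COC(=O)C=C1
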